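**Plan**
- Retrosynthesis: cut the malonate C–O bond, then C11–C12 (sulfone alkylation), then the two allylic bonds C6–C7 and C8–C9 of ring B, and last C9–C10 and C5–C6 on ring A.
- Enabling feature: ring B is a cyclohexene whose alkene carbons C7 and C8 are held only through C6 (on C5) and C9 (on C10), two arms on neighbouring carbons of ring A. A C6 radical and a C9=C11 acceptor form a 4-pentenyl system that cannot close by itself but gives the six-membered ring once an alkyne is taken up between them.
- Forward: ring A comes from 2,4,4-trimethylcyclohex-2-en-1-one, to which the two arms are added. Ring B is then closed in one radical annulation with methyl propiolate, whose ester carbon becomes C17. The C12–C16 unit is joined through the C11 sulfone and the malonate is put on last.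
- Stereochemistry: C5 from a Corey–Bakshi–Shibata reduction relayed by a suprafacial Claisen shift; C10 by addition to the C10 radical anti to the C5 arm; C9 in the ring closure (arm equatorial); the 13E alkene from selenium dioxide oxidation of the (E)-methyl of a prenyl ether.

Key step: step 6

Remark: labdane numbering is used for all carbons (ring A = C1–C5 and C10; ring B = C5–C10; chain C11–C16; C17 on C8; C18 and C19 on C4; C20 on C10). Compounds 1, 5, 10 and 15 are taken as commercial.

**Route**

Step 1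
Reactants: 1 2,4,4-trimethylcyclohex-2-en-1-one
Product: 2 (1R)-2,4,4-trimethylcyclohex-2-en-1-ol
Conditions: (S)-1-methyl-3,3-diphenyl-tetrahydro-1H,3H-pyrrolo[1,2-c][1,3,2]oxazaborole (0.1 equiv), BH3·SMe2, THF, −20 °C; aq. NH4Cl
Reagents that add atoms: none
Why: Corey–Bakshi–Shibata reduction; the α-methyl alkenyl side should act as the large group, so hydride should be delivered to the face that gives the (R)-carbinol by 1,2-reduction.

Step 2
Reactants: 2 (1R)-2,4,4-trimethylcyclohex-2-en-1-ol
Product: 4 ethyl 2-[(1S)-2,6,6-trimethylcyclohex-2-en-1-yl]acetate, via ketene acetal 3 (not isolated)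
Conditions: MeC(OEt)3 (6 equiv), EtCO2H (0.1 equiv), 140 °C, EtOH distilled off
Reagents that add atoms: triethyl orthoacetate, CC(OCC)(OCC)OCC
Why: Johnson–Claisen rearrangement; the suprafacial [3,3] shift should place the two-carbon unit on C5 on the ring face that carried the C–O bond, so C5 (S) follows from the carbinol and the alkene moves to C1=C10.

Step 3
Reactants: 4 ethyl 2-[(1S)-2,6,6-trimethylcyclohex-2-en-1-yl]acetate; 5 (E)-1,2-bis(phenylsulfonyl)ethene
Product: 6 ethyl 2-[(1S,2S)-2,6,6-trimethyl-2-[(E)-2-(phenylsulfonyl)ethenyl]cyclohexyl]acetate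
Conditions: Fe(acac)3 (0.3 equiv), PhSiH3 (2.5 equiv), 5 (2.5 equiv), EtOH/HOCH2CH2OH, 60 °C
Reagents that add atoms: none
Why: Proposed new method: the iron hydride formed from Fe(acac)3 and PhSiH3 should transfer a hydrogen atom to C1 of the trisubstituted alkene (Markovnikov sense), the tertiary C10 radical should add to the electron-poor bis-sulfone 5 and the adduct should expel a phenylsulfonyl radical to leave the (E)-vinyl sulfone, the closest known types being the iron-hydride reductive coupling of alkenes with vinyl sulfones and the radical alkenylation of alkyl radicals with this bis-sulfone; the acceptor should reach the planar C10 radical on the face away from the C5 arm, because attack on the other face must pass either that arm or the syn-axial C4 methyl, which should set C10 with C9 trans to C6.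

Step 4
Reactants: 6 ethyl 2-[(1S,2S)-2,6,6-trimethyl-2-[(E)-2-(phenylsulfonyl)ethenyl]cyclohexyl]acetate
Product: 7 2-[(1S,2S)-2,6,6-trimethyl-2-[(E)-2-(phenylsulfonyl)ethenyl]cyclohexyl]acetic acid
Conditions: LiOH, THF/H2O, 40 °C; then 1 M HCl
Reagents that add atoms: lithium hydroxide, [Li+].[OH-]
Why: ester saponification; hydroxide should attack the unhindered ester carbonyl much faster than the β-carbon of the vinyl sulfone, which is shielded by the quaternary C10.

Step 5
Reactants: 7 2-[(1S,2S)-2,6,6-trimethyl-2-[(E)-2-(phenylsulfonyl)ethenyl]cyclohexyl]acetic acid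
Product: 9 [(E)-2-[(1R,2S)-2-(iodomethyl)-1,3,3-trimethylcyclohexyl]ethenyl]sulfonylbenzene, via acyl hypoiodite 8 (not isolated)
Conditions: PhI(OAc)2, I2, benzene, tungsten lamp, reflux
Reagents that add atoms: iodine, [I][I]
Why: Hunsdiecker-type iododecarboxylation; the acyl hypoiodite should lose CO2 on irradiation and the primary C6 radical is trapped by iodine, which avoids an SN2 displacement at this doubly branched position and does not touch C5.

Step 6
Reactants: 9 [(E)-2-[(1R,2S)-2-(iodomethyl)-1,3,3-trimethylcyclohexyl]ethenyl]sulfonylbenzene; 10 methyl propiolate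
Product: 11 methyl (1R,4aS,8aS)-5,5,8a-trimethyl-1-[(phenylsulfonyl)methyl]-1,4,4a,5,6,7,8,8a-octahydronaphthalene-2-carboxylate
Conditions: 10 (10 equiv), Bu3SnH (1.5 equiv, syringe pump), AIBN (0.2 equiv), benzene (0.01 M in 9), 80 °C
Reagents that add atoms: none
Why: Proposed new method: a tributyltin radical should take iodine from 9, the primary C6 radical (a 4-pentenyl radical, for which 4-exo and 5-endo closure are disfavoured) should add to the unsubstituted carbon of methyl propiolate to form C6–C7, and the α-ester vinyl radical at C8 should then attack C9, the β-carbon of the vinyl sulfone, to form C8–C9 before the α-sulfonyl radical at C11 takes hydrogen from Bu3SnH. The closest known reaction types are the tin-mediated Giese addition of alkyl iodides to propiolates and the cyclization of vinyl radicals onto alkenes (radical annulation). Ring B closes in the 6-exo-trig mode, and the ring alkene is cis by necessity because the vinyl radical inverts freely. The new stereocenter C9 is controlled by ring A: with the C6 and C9 arms both equatorial on the chair, the vinyl sulfone should react in the rotamer in which the C10 methyl eclipses the C9=C11 bond (least allylic 1,3-strain), which puts C11 pseudo-equatorial as in the target. The step needs the C6 radical to meet the alkyne before it is reduced (excess alkyne, low stannane concentration) and needs attack at C9 and not at C11 (exo closure at the β-position of the acceptor); the hindered β-carbon of the vinyl sulfone should also keep addition to a second molecule of 9 slow.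

Step 7
Reactants: 11 methyl (1R,4aS,8aS)-5,5,8a-trimethyl-1-[(phenylsulfonyl)methyl]-1,4,4a,5,6,7,8,8a-octahydronaphthalene-2-carboxylate
Product: 12 [(1R,4aS,8aS)-5,5,8a-trimethyl-1-[(phenylsulfonyl)methyl]-1,4,4a,5,6,7,8,8a-octahydronaphthalen-2-yl]methanol
Conditions: i-Bu2AlH (2.5 equiv), CH2Cl2, −78 to 0 °C; aq. Rochelle salt
Reagents that add atoms: none
Why: 1,2-reduction of a conjugated ester by an aluminium hydride should give the allylic alcohol; the sulfone is inert.

Step 8
Reactants: 12 [(1R,4aS,8aS)-5,5,8a-trimethyl-1-[(phenylsulfonyl)methyl]-1,4,4a,5,6,7,8,8a-octahydronaphthalen-2-yl]methanol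
Product: 14 [[(1S,4aS,8aS)-2,5,5,8a-tetramethyl-1,4,4a,5,6,7,8,8a-octahydronaphthalen-1-yl]methylsulfonyl]benzene, via allylic mesylate 13 (not isolated)
Conditions: MsCl, Et3N, THF, 0 °C; then LiEt3BH, 0 °C to rt
Reagents that add atoms: none
Why: SN2 hydride displacement of a primary allylic mesylate should turn C17 into the methyl group; attack at the unhindered CH2 is expected over the SN2′ path at C7, and the borohydride is not basic enough to touch the sulfone.

Step 9
Reactants: 15 3-methylbut-2-en-1-ol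
Product: 16 tert-butyl(dimethyl)[(3-methylbut-2-en-1-yl)oxy]silane
Conditions: t-BuMe2SiCl, imidazole, CH2Cl2, rt
Reagents that add atoms: tert-butyldimethylsilyl chloride, CC(C)(C)[Si](C)(C)Cl
Why: silylation of a primary alcohol, to protect the future C15 oxygen against the organolithium and amalgam steps.

Step 10
Reactants: 16 tert-butyl(dimethyl)[(3-methylbut-2-en-1-yl)oxy]silane
Product: 17 (2E)-4-[[tert-butyl(dimethyl)silyl]oxy]-2-methylbut-2-en-1-ol
Conditions: SeO2 (0.1 equiv), t-BuOOH, salicylic acid (0.1 equiv), CH2Cl2, rt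
Reagents that add atoms: tert-butyl hydroperoxide, CC(C)(C)OO
Why: selenium dioxide allylic oxidation (ene reaction, then [2,3] shift) should take place at the methyl group trans to the CH2O chain, which fixes the E geometry of the later C13=C14 bond.

Step 11
Reactants: 17 (2E)-4-[[tert-butyl(dimethyl)silyl]oxy]-2-methylbut-2-en-1-ol
Product: 18 [[(2E)-4-bromo-3-methylbut-2-en-1-yl]oxy](tert-butyl)dimethylsilane
Conditions: CBr4, PPh3, CH2Cl2, 0 °C
Reagents that add atoms: carbon tetrabromide, BrC(Br)(Br)Br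
Why: Appel bromination; SN2 at the primary allylic carbon should keep the alkene position and geometry.

Step 12
Reactants: 14 [[(1S,4aS,8aS)-2,5,5,8a-tetramethyl-1,4,4a,5,6,7,8,8a-octahydronaphthalen-1-yl]methylsulfonyl]benzene; 18 [[(2E)-4-bromo-3-methylbut-2-en-1-yl]oxy](tert-butyl)dimethylsilane
Product: 20 tert-butyl(dimethyl)[[(2E)-3-methyl-5-(phenylsulfonyl)-5-[(1S,4aS,8aS)-2,5,5,8a-tetramethyl-1,4,4a,5,6,7,8,8a-octahydronaphthalen-1-yl]pent-2-en-1-yl]oxy]silane, via lithiated sulfone 19 (not isolated)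
Conditions: n-BuLi, THF, −78 °C; then 18, −78 to 0 °C
Reagents that add atoms: none
Why: alkylation of an α-sulfonyl carbanion with a primary allylic bromide (SN2) should form C11–C12; the new center at C11 is formed as both epimers and is removed in the next step.

Step 13
Reactants: 20 tert-butyl(dimethyl)[[(2E)-3-methyl-5-(phenylsulfonyl)-5-[(1S,4aS,8aS)-2,5,5,8a-tetramethyl-1,4,4a,5,6,7,8,8a-octahydronaphthalen-1-yl]pent-2-en-1-yl]oxy]silane
Product: 21 tert-butyl(dimethyl)[[(2E)-3-methyl-5-[(1S,4aS,8aS)-2,5,5,8a-tetramethyl-1,4,4a,5,6,7,8,8a-octahydronaphthalen-1-yl]pent-2-en-1-yl]oxy]silane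
Conditions: Na/Hg (6 % Na), Na2HPO4, MeOH/THF, −20 °C
Reagents that add atoms: none
Why: Julia-type reductive desulfonylation (electron transfer, loss of sulfinate, protonation) should leave C11 as CH2; neither alkene is allylic to C11, so no double-bond shift is expected.

Step 14
Reactants: 21 tert-butyl(dimethyl)[[(2E)-3-methyl-5-[(1S,4aS,8aS)-2,5,5,8a-tetramethyl-1,4,4a,5,6,7,8,8a-octahydronaphthalen-1-yl]pent-2-en-1-yl]oxy]silane
Product: 22 (2E)-3-methyl-5-[(1S,4aS,8aS)-2,5,5,8a-tetramethyl-1,4,4a,5,6,7,8,8a-octahydronaphthalen-1-yl]pent-2-en-1-ol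
Conditions: Bu4NF, THF, rt
Reagents that add atoms: none
Why: fluoride-induced cleavage of the silyl ether should free the allylic alcohol without touching the alkenes.

Step 15
Reactants: 22 (2E)-3-methyl-5-[(1S,4aS,8aS)-2,5,5,8a-tetramethyl-1,4,4a,5,6,7,8,8a-octahydronaphthalen-1-yl]pent-2-en-1-ol
Product: 23 3-[[(2E)-3-methyl-5-[(1S,4aS,8aS)-2,5,5,8a-tetramethyl-1,4,4a,5,6,7,8,8a-octahydronaphthalen-1-yl]pent-2-en-1-yl]oxy]-3-oxopropanoic acid
Conditions: Meldrum's acid (1.2 equiv), toluene, 90 °C
Reagents that add atoms: Meldrum's acid, CC1(C)OC(=O)CC(=O)O1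
Why: alcoholysis of Meldrum's acid; ring opening by the alcohol and loss of acetone should give the hydrogen malonate directly, with no diester.

**Compound list**

1 | 2,4,4-trimethylcyclohex-2-en-1-one | CC1=CC(C)(C)CCC1=O | starting material
2 | (1R)-2,4,4-trimethylcyclohex-2-en-1-ol | O[C@@H]1CCC(C)(C)C=C1C | intermediate
3 | 1-ethoxyethenyl (1R)-2,4,4-trimethylcyclohex-2-en-1-yl ether (ketene acetal) | C=C(OCC)O[C@@H]1CCC(C)(C)C=C1C | intermediate (not isolated)
4 | ethyl 2-[(1S)-2,6,6-trimethylcyclohex-2-en-1-yl]acetate | CCOC(=O)C[C@H]1C(C)(C)CCC=C1C | intermediate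
5 | (E)-1,2-bis(phenylsulfonyl)ethene | O=S(=O)(/C=C/S(=O)(=O)c1ccccc1)c1ccccc1 | starting material
6 | ethyl 2-[(1S,2S)-2,6,6-trimethyl-2-[(E)-2-(phenylsulfonyl)ethenyl]cyclohexyl]acetate | CCOC(=O)C[C@H]1C(C)(C)CCC[C@]1(C)/C=C/S(=O)(=O)c1ccccc1 | intermediate
7 | 2-[(1S,2S)-2,6,6-trimethyl-2-[(E)-2-(phenylsulfonyl)ethenyl]cyclohexyl]acetic acid | OC(=O)C[C@H]1C(C)(C)CCC[C@]1(C)/C=C/S(=O)(=O)c1ccccc1 | intermediate
8 | 2-[(1S,2S)-2,6,6-trimethyl-2-[(E)-2-(phenylsulfonyl)ethenyl]cyclohexyl]acetyl hypoiodite | IOC(=O)C[C@H]1C(C)(C)CCC[C@]1(C)/C=C/S(=O)(=O)c1ccccc1 | intermediate (not isolated)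
9 | [(E)-2-[(1R,2S)-2-(iodomethyl)-1,3,3-trimethylcyclohexyl]ethenyl]sulfonylbenzene | IC[C@H]1C(C)(C)CCC[C@]1(C)/C=C/S(=O)(=O)c1ccccc1 | intermediate
10 | methyl propiolate (methyl prop-2-ynoate) | C#CC(=O)OC | starting material
11 | methyl (1R,4aS,8aS)-5,5,8a-trimethyl-1-[(phenylsulfonyl)methyl]-1,4,4a,5,6,7,8,8a-octahydronaphthalene-2-carboxylate | COC(=O)C1=CC[C@H]2C(C)(C)CCC[C@]2(C)[C@H]1CS(=O)(=O)c1ccccc1 | intermediate
12 | [(1R,4aS,8aS)-5,5,8a-trimethyl-1-[(phenylsulfonyl)methyl]-1,4,4a,5,6,7,8,8a-octahydronaphthalen-2-yl]methanol | OCC1=CC[C@H]2C(C)(C)CCC[C@]2(C)[C@H]1CS(=O)(=O)c1ccccc1 | intermediate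
13 | [(1R,4aS,8aS)-5,5,8a-trimethyl-1-[(phenylsulfonyl)methyl]-1,4,4a,5,6,7,8,8a-octahydronaphthalen-2-yl]methyl methanesulfonate | CS(=O)(=O)OCC1=CC[C@H]2C(C)(C)CCC[C@]2(C)[C@H]1CS(=O)(=O)c1ccccc1 | intermediate (not isolated)
14 | [[(1S,4aS,8aS)-2,5,5,8a-tetramethyl-1,4,4a,5,6,7,8,8a-octahydronaphthalen-1-yl]methylsulfonyl]benzene | CC1=CC[C@H]2C(C)(C)CCC[C@]2(C)[C@H]1CS(=O)(=O)c1ccccc1 | intermediate
15 | 3-methylbut-2-en-1-ol | CC(C)=CCO | starting material
16 | tert-butyl(dimethyl)[(3-methylbut-2-en-1-yl)oxy]silane | CC(C)=CCO[Si](C)(C)C(C)(C)C | intermediate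
17 | (2E)-4-[[tert-butyl(dimethyl)silyl]oxy]-2-methylbut-2-en-1-ol | OC/C(C)=C/CO[Si](C)(C)C(C)(C)C | intermediate
18 | [[(2E)-4-bromo-3-methylbut-2-en-1-yl]oxy](tert-butyl)dimethylsilane | BrC/C(C)=C/CO[Si](C)(C)C(C)(C)C | intermediate
19 | lithium salt of the α-sulfonyl carbanion of 14 | [Li+].CC1=CC[C@H]2C(C)(C)CCC[C@]2(C)[C@H]1[CH-]S(=O)(=O)c1ccccc1 | intermediate (not isolated)
20 | tert-butyl(dimethyl)[[(2E)-3-methyl-5-(phenylsulfonyl)-5-[(1S,4aS,8aS)-2,5,5,8a-tetramethyl-1,4,4a,5,6,7,8,8a-octahydronaphthalen-1-yl]pent-2-en-1-yl]oxy]silane (both epimers at the sulfone carbon) | CC1=CC[C@H]2C(C)(C)CCC[C@]2(C)[C@H]1C(C/C(C)=C/CO[Si](C)(C)C(C)(C)C)S(=O)(=O)c1ccccc1 | intermediate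
21 | tert-butyl(dimethyl)[[(2E)-3-methyl-5-[(1S,4aS,8aS)-2,5,5,8a-tetramethyl-1,4,4a,5,6,7,8,8a-octahydronaphthalen-1-yl]pent-2-en-1-yl]oxy]silane | CC1=CC[C@H]2C(C)(C)CCC[C@]2(C)[C@H]1CC/C(C)=C/CO[Si](C)(C)C(C)(C)C | intermediate
22 | (2E)-3-methyl-5-[(1S,4aS,8aS)-2,5,5,8a-tetramethyl-1,4,4a,5,6,7,8,8a-octahydronaphthalen-1-yl]pent-2-en-1-ol | CC1=CC[C@H]2C(C)(C)CCC[C@]2(C)[C@H]1CC/C(C)=C/CO | intermediate
23 | 3-[[(2E)-3-methyl-5-[(1S,4aS,8aS)-2,5,5,8a-tetramethyl-1,4,4a,5,6,7,8,8a-octahydronaphthalen-1-yl]pent-2-en-1-yl]oxy]-3-oxopropanoic acid | CC1=CC[C@H]2C(C)(C)CCC[C@]2(C)[C@H]1CC/C(C)=C/COC(=O)CC(=O)O | target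

**Step count and risks**

Total step count: 15. Longest linear sequence: 12 steps (steps 1 to 8 and 12 to 15; steps 9 to 11 make the side-chain bromide).

Steps most likely to fail:

1. Step 6. The C6 radical may be reduced, or may add to the vinyl sulfone of a second molecule, before it meets the alkyne; the vinyl radical may be reduced before ring closure; or the ring may close on the wrong face of C9. The fallback sets out from 6 and comes back at 11. Reduction of the ethyl ester with i-Bu2AlH at −78 °C should give 2-[(1S,2S)-2,6,6-trimethyl-2-[(E)-2-(phenylsulfonyl)ethenyl]cyclohexyl]acetaldehyde F1. A Wittig reaction with methyl (triphenylphosphoranylidene)acetate should then give methyl (2E)-4-[(1S,2S)-2,6,6-trimethyl-2-[(E)-2-(phenylsulfonyl)ethenyl]cyclohexyl]but-2-enoate F2. An intramolecular Rauhut–Currier reaction (PMe3, tert-amyl alcohol) should close ring B: the phosphine adds to C7 of the enoate, the enolate carbon C8 adds to C9 of the vinyl sulfone, and loss of the phosphine restores C7=C8 to give 11. In this variant the ester carbon of 6 is kept as C7, so only C8–C9 is made in the ring closure. The open-chain enoate that premature reduction in step 6 would leave is F2, so that material could be fed into the same closure.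

2. Step 3. The tertiary C10 radical may be quenched by hydrogen transfer before it reaches the acceptor, the acceptor may be reduced by the iron hydride, or the sulfonyl radical may not be turned over. The fallback sets out from 4 and comes back at 6, using known reactions only. Iron-hydride hydroalkynylation of the alkene with phenyl [(triisopropylsilyl)ethynyl] sulfone (Fe(acac)3, PhSiH3) should give ethyl 2-[(1S,2S)-2,6,6-trimethyl-2-[2-[tri(propan-2-yl)silyl]ethynyl]cyclohexyl]acetate F3. Bu4NF should then give ethyl 2-[(1S,2S)-2-ethynyl-2,6,6-trimethylcyclohexyl]acetate F4. Radical addition of PhSH (AIBN) should give ethyl 2-[(1S,2S)-2,6,6-trimethyl-2-[2-(phenylsulfanyl)ethenyl]cyclohexyl]acetate F5 as an alkene mixture. Oxidation with m-CPBA, followed by equilibration of the alkene with a trace of PhSNa, should give the (E)-vinyl sulfone 6.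

3. Step 2. The allylic orthoester may ionize under the acid and lose a proton to a diene, or the [3,3] shift may be too slow because the new bond forms next to the quaternary C4. The fallback sets out from 2 and comes back at 9; it moves one carbon by a [2,3] shift at low temperature, so no decarboxylation is needed. Etherification with KH and Bu3SnCH2I should give tributyl[[[(1R)-2,4,4-trimethylcyclohex-2-en-1-yl]oxy]methyl]stannane F6. Tin–lithium exchange with n-BuLi at −78 °C and Still–Wittig rearrangement should give [(1S)-2,6,6-trimethylcyclohex-2-en-1-yl]methanol F7. Alkenylation under the conditions of step 3 should give [(1S,2S)-2,6,6-trimethyl-2-[(E)-2-(phenylsulfonyl)ethenyl]cyclohexyl]methanol F8. Iodination with PPh3, I2 and imidazole in hot toluene should give 9.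

**Further compounds**

F1 | step 6 | 2-[(1S,2S)-2,6,6-trimethyl-2-[(E)-2-(phenylsulfonyl)ethenyl]cyclohexyl]acetaldehyde | O=CC[C@H]1C(C)(C)CCC[C@]1(C)/C=C/S(=O)(=O)c1ccccc1
F2 | step 6 | methyl (2E)-4-[(1S,2S)-2,6,6-trimethyl-2-[(E)-2-(phenylsulfonyl)ethenyl]cyclohexyl]but-2-enoate | COC(=O)/C=C/C[C@H]1C(C)(C)CCC[C@]1(C)/C=C/S(=O)(=O)c1ccccc1
F3 | step 3 | ethyl 2-[(1S,2S)-2,6,6-trimethyl-2-[2-[tri(propan-2-yl)silyl]ethynyl]cyclohexyl]acetate | CCOC(=O)C[C@H]1C(C)(C)CCC[C@]1(C)C#C[Si](C(C)C)(C(C)C)C(C)C
F4 | step 3 | ethyl 2-[(1S,2S)-2-ethynyl-2,6,6-trimethylcyclohexyl]acetate | CCOC(=O)C[C@H]1C(C)(C)CCC[C@]1(C)C#C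
F5 | step 3 | ethyl 2-[(1S,2S)-2,6,6-trimethyl-2-[2-(phenylsulfanyl)ethenyl]cyclohexyl]acetate (alkene mixture) | CCOC(=O)C[C@H]1C(C)(C)CCC[C@]1(C)C=CSc1ccccc1
F6 | step 2 | tributyl[[[(1R)-2,4,4-trimethylcyclohex-2-en-1-yl]oxy]methyl]stannane | CCCC[Sn](CCCC)(CCCC)CO[C@@H]1CCC(C)(C)C=C1C
F7 | step 2 | [(1S)-2,6,6-trimethylcyclohex-2-en-1-yl]methanol | OC[C@H]1C(C)(C)CCC=C1C
F8 | step 2 | [(1S,2S)-2,6,6-trimethyl-2-[(E)-2-(phenylsulfonyl)ethenyl]cyclohexyl]methanol | OC[C@H]1C(C)(C)CCC[C@]1(C)/C=C/S(=O)(=O)c1ccccc1
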